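**Retrosynthetic overview**
1. Last bond: Wittig olefination at C11=C12 between the triol-end C15 phosphonium salt 37 and the ε-end C25 hydroxy-aldehyde 22 (all hydroxyls free, no final deprotection).
2. 22 comes from the ε-end C15 aldehyde 14 and the C10 phosphonium acetal 19 (made from C10-dialdehyde 15) by Wittig olefination at C11'=C12'.
3. The ε ring is the only ring closed in the route, in step 1: Michael addition of ethyl acetoacetate to mesityl oxide, then intramolecular aldol condensation. Hydride reduction, lipase resolution and HWE chain extension follow.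
4. The trihydroxy ring is bought as ketoisophorone: ene-reductase and hydride reduction give actinol, then enol triflate, Sonogashira coupling, OH-directed syn-dihydroxylation, alkyne-to-(E)-alkene reduction, oxidation, vinyl Grignard addition and phosphonium salt formation.
5. Three branches (ε end, C10 linker, triol end) meet in steps 12 and 25.

Assumption: racemic but-3-yn-2-ol is used, so 30–34 and 36 are epimer pairs at the side-chain carbinol carbon (no stereo mark there); this centre disappears in 35 and 37. Compounds 3–6 are racemic. Carotenoid numbering (C1–C6 ring, C7 onward chain, primed for the ε end) is used in the comments.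

**Step 1**
Reactants: 1 mesityl oxide; 2 ethyl acetoacetate
Product: 5 racemic ethyl 2,6,6-trimethyl-4-oxocyclohex-2-ene-1-carboxylate, via Michael adduct 3 (not isolated), via aldol ketol 4 (not isolated)
Conditions: ZnCl2 (0.2 equiv), heptane/toluene, reflux, Dean–Stark, 48 h; distillation
Reagents that add atoms: none
Why: Robinson-type annulation in which Lewis-acid-promoted Michael addition gives 1,5-diketone 3, whose methyl-ketone enol attacks the zinc-chelated β-keto-ester carbonyl in an intramolecular aldol reaction that closes the six-membered ring (ketol 4) before dehydration to the conjugated enone; the product is racemic.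

**Step 2**
Reactants: 5 racemic keto ester
Product: 6 racemic ethyl (1RS,4RS)-4-hydroxy-2,6,6-trimethylcyclohex-2-ene-1-carboxylate (trans)
Conditions: LiBH(s-Bu)3 (1.1 equiv), THF, −78 °C; aq. NH4Cl; chromatography removes the minor cis isomer
Reagents that add atoms: none
Why: 1,2-hydride reduction of the β,β-disubstituted enone; the bulky hydride enters anti to the axial C6 methyl group (the ester is pseudoaxial to avoid A(1,2) strain), so the hydroxyl ends trans to the ester.

**Step 3**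
Reactants: 6 racemic trans hydroxy ester
Product: 7 ethyl (1R,4R)-4-hydroxy-2,6,6-trimethylcyclohex-2-ene-1-carboxylate
Conditions: lipase AK (Pseudomonas fluorescens lipase), vinyl acetate (3 equiv), MTBE, 30 °C, stop near 52% conversion; chromatography
Reagents that add atoms: none
Why: enzymatic kinetic resolution by irreversible transesterification; the lipase is expected to acylate the (1S,4S) alcohol (CH2–CMe2 side as the large group), leaving the (1R,4R) alcohol in high ee.

**Step 4**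
Reactants: 7 (1R,4R) hydroxy ester
Product: 8 ethyl (1R,4R)-2,6,6-trimethyl-4-(triethylsilyloxy)cyclohex-2-ene-1-carboxylate
Conditions: Et3SiCl (1.2 equiv), imidazole (2 equiv), DMF, 0 °C to rt
Reagents that add atoms: chlorotriethylsilane CC[Si](Cl)(CC)CC
Why: silyl ether protection of the allylic alcohol so that later hydride reductions and the allylic oxidation in step 8 leave it untouched; no stereocentre is affected.

**Step 5**
Reactants: 8 silyl ether ester
Product: 9 (1R,4R)-2,6,6-trimethyl-4-(triethylsilyloxy)cyclohex-2-ene-1-carbaldehyde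
Conditions: i-Bu2AlH (1.1 equiv), toluene, −78 °C; MeOH, then aq. Rochelle salt, cold work-up
Reagents that add atoms: none
Why: partial hydride reduction of the hindered ester stops at the aldehyde level at −78 °C; the cold, base-free work-up keeps the α-stereocentre and the β,γ-alkene in place.

**Step 6**
Reactants: 9 aldehyde; 10 triethyl 3-methyl-4-phosphonocrotonate
Product: 12 ethyl (2E,4E)-3-methyl-5-[(1R,4R)-2,6,6-trimethyl-4-(triethylsilyloxy)cyclohex-2-en-1-yl]penta-2,4-dienoate, via lithiated phosphonate 11 (not isolated)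
Conditions: 10 (1.3 equiv), LiN(SiMe3)2 (1.25 equiv), THF/DMPU, −78 °C; then 9, −78 to 0 °C; chromatography removes the minor 2Z isomer
Reagents that add atoms: none
Why: Horner–Wadsworth–Emmons olefination with the vinylogous phosphonate gives the new C7'=C8' bond E-selectively; addition at −78 °C is faster than enolisation of 9, so C6' keeps its configuration.

**Step 7**
Reactants: 12 dienoate
Product: 13 (2E,4E)-3-methyl-5-[(1R,4R)-2,6,6-trimethyl-4-(triethylsilyloxy)cyclohex-2-en-1-yl]penta-2,4-dien-1-ol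
Conditions: i-Bu2AlH (2.3 equiv), CH2Cl2, −78 °C; aq. Rochelle salt
Reagents that add atoms: none
Why: 1,2-hydride reduction of the conjugated ester to the allylic alcohol without touching the diene or the silyl ether.

**Step 8**
Reactants: 13 dienol
Product: 14 (2E,4E)-3-methyl-5-[(1R,4R)-2,6,6-trimethyl-4-(triethylsilyloxy)cyclohex-2-en-1-yl]penta-2,4-dienal
Conditions: MnO2 (activated, 15 equiv), CH2Cl2, rt
Reagents that add atoms: none
Why: chemoselective allylic oxidation of the primary dienylic alcohol; the ring allylic oxygen is silylated and stays intact.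

**Step 9**
Reactants: 15 (2E,4E,6E)-2,7-dimethylocta-2,4,6-trienedial
Product: 16 (2E,4E,6E)-7-(5,5-dimethyl-1,3-dioxan-2-yl)-2-methylocta-2,4,6-trienal
Conditions: neopentyl glycol (1.0 equiv), PPTS (2 mol %), toluene, 50 °C, reduced pressure (azeotropic water removal); chromatography, 15 and bis-acetal recycled
Reagents that add atoms: neopentyl glycol OCC(C)(C)CO
Why: statistical mono-acetalisation; the first acetal removes the cross-conjugated acceptor and slows the second.

**Step 10**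
Reactants: 16 monoacetal aldehyde
Product: 17 (2E,4E,6E)-7-(5,5-dimethyl-1,3-dioxan-2-yl)-2-methylocta-2,4,6-trien-1-ol
Conditions: NaBH4 (0.5 equiv), EtOH/THF, 0 °C
Reagents that add atoms: none
Why: 1,2-borohydride reduction of the enal; the acetal is inert to hydride.

**Step 11**
Reactants: 17 trienol
Product: 19 [(2E,4E,6E)-7-(5,5-dimethyl-1,3-dioxan-2-yl)-2-methylocta-2,4,6-trien-1-yl]triphenylphosphonium bromide, via allylic bromide 18 (not isolated)
Conditions: CBr4 (1.1 equiv), PPh3 (1.1 equiv), CH2Cl2, −20 to 0 °C; then PPh3 (1.2 equiv), rt, 12 h; precipitation with Et2O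
Reagents that add atoms: carbon tetrabromide BrC(Br)(Br)Br; triphenylphosphine c1ccc(cc1)P(c1ccccc1)c1ccccc1
Why: Appel bromination under neutral conditions (acetal-safe), then SN2 quaternisation of the primary allylic bromide by PPh3.

**Step 12**
Reactants: 14 ε-end C15 aldehyde; 19 C10 phosphonium acetal
Product: 21 (3R,6R)-3-(triethylsilyloxy)-12'-apo-ε-caroten-12'-al neopentyl glycol acetal, via phosphorus ylide 20 (not isolated)
Conditions: 19 (1.1 equiv), NaN(SiMe3)2 (1.05 equiv), THF, −78 to 0 °C; then 14, 0 °C to rt; then heptane, 80 °C, 2 h (Z to E equilibration)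
Reagents that add atoms: none
Why: Wittig olefination of the semi-stabilised trienyl ylide forms C11'=C12'; the unhindered 11'Z isomer equilibrates thermally to all-E, and no stereocentre is involved.

**Step 13**
Reactants: 21 C25 acetal silyl ether
Product: 22 (3R,6R)-3-hydroxy-12'-apo-ε-caroten-12'-al
Conditions: AcOH/THF/H2O (3:1:1), rt to 35 °C, dark
Reagents that add atoms: water O
Why: mild acid hydrolysis cleaves the polyenal acetal (through a conjugated oxocarbenium ion) and the triethylsilyl ether together, while the acid-sensitive allylic C3' alcohol survives.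

**Step 14**
Reactants: 23 ketoisophorone
Product: 24 (6R)-2,2,6-trimethylcyclohexane-1,4-dione
Conditions: OYE2 ene-reductase, NADP+ (cat.), glucose dehydrogenase, D-glucose (1.5 equiv), phosphate buffer pH 7, 30 °C; extraction
Reagents that add atoms: none
Why: enzymatic asymmetric conjugate reduction of the enedione C=C (flavin hydride to the β-carbon, protonation of the methyl-bearing α-carbon on the enzyme) sets 6R.

**Step 15**
Reactants: 24 (6R)-dione
Product: 25 (4R,6R)-4-hydroxy-2,2,6-trimethylcyclohexan-1-one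
Conditions: LiBH(s-Bu)3 (1.05 equiv), THF, −78 °C; aq. NH4Cl
Reagents that add atoms: none
Why: chemoselective hydride reduction of the unhindered C4 ketone (C1 is flanked by a quaternary and a tertiary carbon); equatorial attack, forced by the axial C2 methyl group, gives the axial alcohol trans to the C6 methyl group.

**Step 16**
Reactants: 25 (4R,6R)-hydroxy ketone
Product: 26 (4R,6R)-4-(tert-butyldimethylsilyloxy)-2,2,6-trimethylcyclohexan-1-one
Conditions: t-BuMe2SiCl (1.3 equiv), imidazole (2.5 equiv), DMF, rt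
Reagents that add atoms: tert-butyldimethylsilyl chloride CC(C)(C)[Si](C)(C)Cl
Why: silyl ether protection so that the enolate triflation in step 17 touches only the ketone.

**Step 17**
Reactants: 26 silyloxy ketone
Product: 28 (4R)-4-(tert-butyldimethylsilyloxy)-2,6,6-trimethylcyclohex-1-en-1-yl trifluoromethanesulfonate, via lithium enolate 27 (not isolated)
Conditions: LiN(i-Pr)2 (1.2 equiv), THF, −78 °C, 1 h; then PhNTf2 (1.2 equiv), −78 °C to rt
Reagents that add atoms: N-phenylbis(trifluoromethanesulfonimide) O=S(=O)(N(c1ccccc1)S(=O)(=O)C(F)(F)F)C(F)(F)F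
Why: enolate O-triflation; the ketone can enolise only towards C6, which gives the tetrasubstituted C5=C6 enol triflate of the carotenoid ring (the old C6 stereocentre is meant to be lost).

**Step 18**
Reactants: 28 enol triflate; 29 but-3-yn-2-ol
Product: 30 4-[(4R)-4-(tert-butyldimethylsilyloxy)-2,6,6-trimethylcyclohex-1-en-1-yl]but-3-yn-2-ol
Conditions: Pd(PPh3)4 (5 mol %), CuI (10 mol %), Et3N (3 equiv), DMF, rt to 40 °C
Reagents that add atoms: none
Why: Sonogashira coupling of the hindered enol triflate with the terminal alkyne (zerovalent palladium with copper acetylide transmetallation) attaches C7–C10 and leaves the C3 stereocentre alone.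

**Step 19**
Reactants: 30 silyloxy enyne
Product: 31 (1R)-4-(3-hydroxybut-1-yn-1-yl)-3,5,5-trimethylcyclohex-3-en-1-ol
Conditions: Bu4NF (1.2 equiv), THF, rt
Reagents that add atoms: none
Why: fluoride desilylation frees the homoallylic ring hydroxyl that has to direct step 20.

**Step 20**
Reactants: 31 enyne diol
Product: 33 (1S,2S,4S)-1-(3-hydroxybut-1-yn-1-yl)-2,6,6-trimethylcyclohexane-1,2,4-triol, via osmate ester 32 (not isolated)
Conditions: OsO4 (1.05 equiv), TMEDA (1.1 equiv), CH2Cl2, −78 °C, 2 h; then sat. aq. Na2SO3, THF, reflux, 2 h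
Reagents that add atoms: osmium tetroxide O=[Os](=O)(=O)=O
Why: hydrogen-bond-directed syn-dihydroxylation; the OsO4·TMEDA complex is held by the homoallylic ring hydroxyl and adds both oxygens suprafacially to the C5=C6 face syn to it, giving the all-cis 3,5,6-triol with the alkynyl group trans, while the alkyne is far less reactive.

**Step 21**
Reactants: 33 alkynyl tetrol
Product: 34 (1R,2S,4S)-1-[(1E)-3-hydroxybut-1-en-1-yl]-2,6,6-trimethylcyclohexane-1,2,4-triol
Conditions: LiAlH4 (5 equiv), THF, 0 °C to reflux; Fieser work-up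
Reagents that add atoms: none
Why: hydroxyl-directed trans-hydroalumination of the propargylic diol gives only the (E)-alkene at C7=C8; the descriptor at C1 changes only because the substituent ranking changes.

**Step 22**
Reactants: 34 allylic tetrol
Product: 35 (3E)-4-[(1R,2S,4S)-1,2,4-trihydroxy-2,6,6-trimethylcyclohexyl]but-3-en-2-one
Conditions: MnO2 (activated, 10 equiv), CH2Cl2, rt, stopped at full conversion (about 2 h)
Reagents that add atoms: none
Why: chemoselective allylic oxidation of the secondary allylic alcohol only (the saturated C3 alcohol and the tertiary diol are much slower); both side-chain epimers converge on one enone.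

**Step 23**
Reactants: 35 trihydroxy enone
Product: 36 (1R,2S,4S)-1-[(1E)-3-hydroxy-3-methylpenta-1,4-dien-1-yl]-2,6,6-trimethylcyclohexane-1,2,4-triol
Conditions: CH2=CHMgBr (5 equiv), THF, −40 to 0 °C; aq. NH4Cl
Reagents that add atoms: vinylmagnesium bromide C=C[Mg]Br
Why: Grignard 1,2-addition to the enone after the three hydroxyls are deprotonated by excess reagent; the new carbinol centre needs no control because it is lost in step 24.

**Step 24**
Reactants: 36 vinyl carbinol
Product: 37 [(2E,4E)-3-methyl-5-[(1R,2S,4S)-1,2,4-trihydroxy-2,6,6-trimethylcyclohexyl]penta-2,4-dien-1-yl]triphenylphosphonium bromide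
Conditions: PPh3·HBr (1.0 equiv), MeOH, 0 °C to rt, 12 h; precipitation and recrystallisation (EtOAc/CH2Cl2) to the (2E,4E) salt
Reagents that add atoms: triphenylphosphine hydrobromide [Br-].c1ccc(cc1)[PH+](c1ccccc1)c1ccccc1
Why: acid-mediated ionisation of the doubly allylic tertiary alcohol and SN1' capture of the pentadienyl cation by PPh3 at the unhindered terminus (allylic transposition); with exactly one equivalent of acid the medium ends neutral, which protects the tertiary allylic 6-OH.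

**Step 25**
Reactants: 37 triol-end phosphonium bromide; 22 ε-end C25 hydroxy-aldehyde
Product: 39 5,6-dihydroxylutein (the target), via phosphorus ylide 38 (not isolated)
Conditions: 37 (1.1 equiv), 22 (1.0 equiv), NaOMe (1.3 equiv), MeOH/CH2Cl2, 0 °C to rt, argon, dark; then EtOH, reflux, 3 h (Z to E); crystallisation
Reagents that add atoms: none
Why: Wittig olefination forms C11=C12; the free hydroxyls are tolerated by the semi-stabilised ylide, no stereocentre is touched, and heating equilibrates the 11Z isomer to the all-E polyene.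

**Compound list**
1 | mesityl oxide (4-methylpent-3-en-2-one) | CC(C)=CC(C)=O | starting material
2 | ethyl acetoacetate | CCOC(=O)CC(C)=O | starting material
3 | ethyl 2-acetyl-3,3-dimethyl-5-oxohexanoate (racemic Michael adduct) | CCOC(=O)C(C(C)=O)C(C)(C)CC(C)=O | intermediate
4 | ethyl 2-hydroxy-2,6,6-trimethyl-4-oxocyclohexane-1-carboxylate (racemic aldol ketol) | CCOC(=O)C1C(C)(O)CC(=O)CC1(C)C | intermediate
5 | ethyl 2,6,6-trimethyl-4-oxocyclohex-2-ene-1-carboxylate (racemic) | CCOC(=O)C1C(C)=CC(=O)CC1(C)C | intermediate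
6 | ethyl (1RS,4RS)-4-hydroxy-2,6,6-trimethylcyclohex-2-ene-1-carboxylate (racemic trans isomer, one enantiomer drawn) | CC1=C[C@H](O)CC(C)(C)[C@H]1C(=O)OCC | intermediate
7 | ethyl (1R,4R)-4-hydroxy-2,6,6-trimethylcyclohex-2-ene-1-carboxylate | CC1=C[C@H](O)CC(C)(C)[C@H]1C(=O)OCC | intermediate
8 | ethyl (1R,4R)-2,6,6-trimethyl-4-(triethylsilyloxy)cyclohex-2-ene-1-carboxylate | CC1=C[C@H](O[Si](CC)(CC)CC)CC(C)(C)[C@H]1C(=O)OCC | intermediate
9 | (1R,4R)-2,6,6-trimethyl-4-(triethylsilyloxy)cyclohex-2-ene-1-carbaldehyde | CC1=C[C@H](O[Si](CC)(CC)CC)CC(C)(C)[C@H]1C=O | intermediate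
10 | triethyl 3-methyl-4-phosphonocrotonate, ethyl (2E)-4-(diethoxyphosphoryl)-3-methylbut-2-enoate | CCOC(=O)/C=C(\C)CP(=O)(OCC)OCC | starting material
11 | lithium salt of the phosphonate carbanion of 10 | [Li+].CCOC(=O)/C=C(\C)[CH-]P(=O)(OCC)OCC | intermediate
12 | ethyl (2E,4E)-3-methyl-5-[(1R,4R)-2,6,6-trimethyl-4-(triethylsilyloxy)cyclohex-2-en-1-yl]penta-2,4-dienoate | CC1=C[C@H](O[Si](CC)(CC)CC)CC(C)(C)[C@H]1/C=C/C(C)=C/C(=O)OCC | intermediate
13 | (2E,4E)-3-methyl-5-[(1R,4R)-2,6,6-trimethyl-4-(triethylsilyloxy)cyclohex-2-en-1-yl]penta-2,4-dien-1-ol | CC1=C[C@H](O[Si](CC)(CC)CC)CC(C)(C)[C@H]1/C=C/C(C)=C/CO | intermediate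
14 | (2E,4E)-3-methyl-5-[(1R,4R)-2,6,6-trimethyl-4-(triethylsilyloxy)cyclohex-2-en-1-yl]penta-2,4-dienal | CC1=C[C@H](O[Si](CC)(CC)CC)CC(C)(C)[C@H]1/C=C/C(C)=C/C=O | intermediate
15 | (2E,4E,6E)-2,7-dimethylocta-2,4,6-trienedial (C10-dialdehyde) | O=C/C(C)=C/C=C/C=C(C)/C=O | starting material
16 | (2E,4E,6E)-7-(5,5-dimethyl-1,3-dioxan-2-yl)-2-methylocta-2,4,6-trienal | CC1(C)COC(OC1)/C(C)=C/C=C/C=C(C)/C=O | intermediate
17 | (2E,4E,6E)-7-(5,5-dimethyl-1,3-dioxan-2-yl)-2-methylocta-2,4,6-trien-1-ol | CC1(C)COC(OC1)/C(C)=C/C=C/C=C(C)/CO | intermediate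
18 | 2-[(2E,4E,6E)-8-bromo-7-methylocta-2,4,6-trien-2-yl]-5,5-dimethyl-1,3-dioxane | CC1(C)COC(OC1)/C(C)=C/C=C/C=C(C)/CBr | intermediate
19 | [(2E,4E,6E)-7-(5,5-dimethyl-1,3-dioxan-2-yl)-2-methylocta-2,4,6-trien-1-yl]triphenylphosphonium bromide | CC1(C)COC(OC1)/C(C)=C/C=C/C=C(C)/C[P+](c1ccccc1)(c1ccccc1)c1ccccc1.[Br-] | intermediate
20 | ylide of 19, [(2E,4E,6E)-7-(5,5-dimethyl-1,3-dioxan-2-yl)-2-methylocta-2,4,6-trien-1-ylidene]triphenylphosphorane | CC1(C)COC(OC1)/C(C)=C/C=C/C=C(C)/C=P(c1ccccc1)(c1ccccc1)c1ccccc1 | intermediate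
21 | (3R,6R)-3-(triethylsilyloxy)-12'-apo-ε-caroten-12'-al neopentyl glycol acetal, 2-[(2E,4E,6E,8E,10E,12E)-7,11-dimethyl-13-[(1R,4R)-2,6,6-trimethyl-4-(triethylsilyloxy)cyclohex-2-en-1-yl]trideca-2,4,6,8,10,12-hexaen-2-yl]-5,5-dimethyl-1,3-dioxane | CC1=C[C@H](O[Si](CC)(CC)CC)CC(C)(C)[C@H]1/C=C/C(C)=C/C=C/C(C)=C/C=C/C=C(C)/C1OCC(C)(C)CO1 | intermediate
22 | (3R,6R)-3-hydroxy-12'-apo-ε-caroten-12'-al, (2E,4E,6E,8E,10E,12E)-13-[(1R,4R)-4-hydroxy-2,6,6-trimethylcyclohex-2-en-1-yl]-2,7,11-trimethyltrideca-2,4,6,8,10,12-hexaenal | CC1=C[C@H](O)CC(C)(C)[C@H]1/C=C/C(C)=C/C=C/C(C)=C/C=C/C=C(C)/C=O | intermediate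
23 | ketoisophorone (2,6,6-trimethylcyclohex-2-ene-1,4-dione) | CC1=CC(=O)CC(C)(C)C1=O | starting material
24 | (6R)-2,2,6-trimethylcyclohexane-1,4-dione | C[C@@H]1CC(=O)CC(C)(C)C1=O | intermediate
25 | (4R,6R)-4-hydroxy-2,2,6-trimethylcyclohexan-1-one | C[C@@H]1C[C@@H](O)CC(C)(C)C1=O | intermediate
26 | (4R,6R)-4-(tert-butyldimethylsilyloxy)-2,2,6-trimethylcyclohexan-1-one | C[C@@H]1C[C@@H](O[Si](C)(C)C(C)(C)C)CC(C)(C)C1=O | intermediate
27 | lithium (4R)-4-(tert-butyldimethylsilyloxy)-2,6,6-trimethylcyclohex-1-en-1-olate | [Li]OC1=C(C)C[C@@H](O[Si](C)(C)C(C)(C)C)CC1(C)C | intermediate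
28 | (4R)-4-(tert-butyldimethylsilyloxy)-2,6,6-trimethylcyclohex-1-en-1-yl trifluoromethanesulfonate | FC(F)(F)S(=O)(=O)OC1=C(C)C[C@@H](O[Si](C)(C)C(C)(C)C)CC1(C)C | intermediate
29 | but-3-yn-2-ol (racemic) | CC(O)C#C | starting material
30 | 4-[(4R)-4-(tert-butyldimethylsilyloxy)-2,6,6-trimethylcyclohex-1-en-1-yl]but-3-yn-2-ol (side-chain epimers) | CC(O)C#CC1=C(C)C[C@@H](O[Si](C)(C)C(C)(C)C)CC1(C)C | intermediate
31 | (1R)-4-(3-hydroxybut-1-yn-1-yl)-3,5,5-trimethylcyclohex-3-en-1-ol (side-chain epimers) | CC(O)C#CC1=C(C)C[C@@H](O)CC1(C)C | intermediate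
32 | cyclic osmate ester (hexavalent osmium, TMEDA adduct) across the 5,6-oxygens of 33 | CC(O)C#C[C@@]1(O[Os]2(=O)=O)C(C)(C)C[C@H](O)C[C@]1(C)O2.CN(C)CCN(C)C | intermediate
33 | (1S,2S,4S)-1-(3-hydroxybut-1-yn-1-yl)-2,6,6-trimethylcyclohexane-1,2,4-triol (side-chain epimers) | CC(O)C#C[C@@]1(O)C(C)(C)C[C@H](O)C[C@]1(C)O | intermediate
34 | (1R,2S,4S)-1-[(1E)-3-hydroxybut-1-en-1-yl]-2,6,6-trimethylcyclohexane-1,2,4-triol (side-chain epimers) | CC(O)/C=C/[C@@]1(O)C(C)(C)C[C@H](O)C[C@]1(C)O | intermediate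
35 | (3E)-4-[(1R,2S,4S)-1,2,4-trihydroxy-2,6,6-trimethylcyclohexyl]but-3-en-2-one | CC(=O)/C=C/[C@@]1(O)C(C)(C)C[C@H](O)C[C@]1(C)O | intermediate
36 | (1R,2S,4S)-1-[(1E)-3-hydroxy-3-methylpenta-1,4-dien-1-yl]-2,6,6-trimethylcyclohexane-1,2,4-triol (side-chain epimers) | C=CC(C)(O)/C=C/[C@@]1(O)C(C)(C)C[C@H](O)C[C@]1(C)O | intermediate
37 | [(2E,4E)-3-methyl-5-[(1R,2S,4S)-1,2,4-trihydroxy-2,6,6-trimethylcyclohexyl]penta-2,4-dien-1-yl]triphenylphosphonium bromide | C(/C=C(C)/C=C/[C@@]1(O)C(C)(C)C[C@H](O)C[C@]1(C)O)[P+](c1ccccc1)(c1ccccc1)c1ccccc1.[Br-] | intermediate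
38 | ylide of 37, [(2E,4E)-3-methyl-5-[(1R,2S,4S)-1,2,4-trihydroxy-2,6,6-trimethylcyclohexyl]penta-2,4-dien-1-ylidene]triphenylphosphorane | C(/C=C(C)/C=C/[C@@]1(O)C(C)(C)C[C@H](O)C[C@]1(C)O)=P(c1ccccc1)(c1ccccc1)c1ccccc1 | intermediate
39 | 5,6-dihydroxylutein, (3S,5S,6R,3'R,6'R)-5,6-dihydro-β,ε-carotene-3,5,6,3'-tetrol | CC1=C[C@H](O)CC(C)(C)[C@H]1/C=C/C(C)=C/C=C/C(C)=C/C=C/C=C(C)/C=C/C=C(C)/C=C/[C@@]1(O)C(C)(C)C[C@H](O)C[C@]1(C)O | target

**Totals**
Total step count: 25.
Longest linear sequence: 12 steps (steps 14–24, then 25). The ε-end branch is 11 steps (1–8, 12, 13, 25) and the C10 branch is 6 (9–11, 12, 13, 25).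

**Steps most likely to fail**

Step 20 (facial selectivity of the dihydroxylation; the axial methyl group at C1 may oppose delivery syn to the 3-OH).

Step 24 (acid may trigger cyclisation or semipinacol shift at the tertiary allylic 6-OH instead of clean capture by PPh3). The fallback reverses the polarity of the last coupling; it sets out from 35 (22 is modified in parallel) and comes back at 39.
- Triol side: silylation with 1-(trimethylsilyl)imidazole gives (3E)-4-[(1R,2S,4S)-2,6,6-trimethyl-1,2,4-tris(trimethylsilyloxy)cyclohexyl]but-3-en-2-one F3. HWE reaction with diethyl cyanomethylphosphonate (NaH, THF) gives (2E,4E)-3-methyl-5-[(1R,2S,4S)-2,6,6-trimethyl-1,2,4-tris(trimethylsilyloxy)cyclohexyl]penta-2,4-dienenitrile F4. i-Bu2AlH at −78 °C, then wet silica, gives (2E,4E)-3-methyl-5-[(1R,2S,4S)-2,6,6-trimethyl-1,2,4-tris(trimethylsilyloxy)cyclohexyl]penta-2,4-dienal F5.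
- ε side: NaBH4 reduces 22 to (2E,4E,6E,8E,10E,12E)-13-[(1R,4R)-4-hydroxy-2,6,6-trimethylcyclohex-2-en-1-yl]-2,7,11-trimethyltrideca-2,4,6,8,10,12-hexaen-1-ol F6. PPh3·HBr converts it into [(2E,4E,6E,8E,10E,12E)-13-[(1R,4R)-4-hydroxy-2,6,6-trimethylcyclohex-2-en-1-yl]-2,7,11-trimethyltrideca-2,4,6,8,10,12-hexaen-1-yl]triphenylphosphonium bromide F7.
- Coupling: Wittig reaction of F7 with F5 (NaN(SiMe3)2, THF) gives 5,6-dihydroxylutein 3,5,6-tris(trimethylsilyl) ether F8, and Bu4NF gives 39.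

Step 3 (the lipase may show low or reversed enantioselectivity on this small, pseudoaxial allylic alcohol). The fallback sets out from 6 and comes back at 7. Racemic 6 is esterified with (S)-2-methoxy-2-phenylacetic acid (DCC, DMAP, CH2Cl2) to give ethyl (1R,4R)-4-{[(2S)-2-methoxy-2-phenylacetyl]oxy}-2,6,6-trimethylcyclohex-2-ene-1-carboxylate F1 together with ethyl (1S,4S)-4-{[(2S)-2-methoxy-2-phenylacetyl]oxy}-2,6,6-trimethylcyclohex-2-ene-1-carboxylate F2. The diastereomers are separated by chromatography or crystallisation, and F1 is cleaved with K2CO3 in ethanol to give 7.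

**Further compounds**
F1 | step 3 | ethyl (1R,4R)-4-{[(2S)-2-methoxy-2-phenylacetyl]oxy}-2,6,6-trimethylcyclohex-2-ene-1-carboxylate | CC1=C[C@H](OC(=O)[C@@H](OC)c2ccccc2)CC(C)(C)[C@H]1C(=O)OCC
F2 | step 3 | ethyl (1S,4S)-4-{[(2S)-2-methoxy-2-phenylacetyl]oxy}-2,6,6-trimethylcyclohex-2-ene-1-carboxylate | CC1=C[C@@H](OC(=O)[C@@H](OC)c2ccccc2)CC(C)(C)[C@@H]1C(=O)OCC
F3 | step 24 | (3E)-4-[(1R,2S,4S)-2,6,6-trimethyl-1,2,4-tris(trimethylsilyloxy)cyclohexyl]but-3-en-2-one | CC(=O)/C=C/[C@@]1(O[Si](C)(C)C)C(C)(C)C[C@H](O[Si](C)(C)C)C[C@]1(C)O[Si](C)(C)C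
F4 | step 24 | (2E,4E)-3-methyl-5-[(1R,2S,4S)-2,6,6-trimethyl-1,2,4-tris(trimethylsilyloxy)cyclohexyl]penta-2,4-dienenitrile | N#C/C=C(C)/C=C/[C@@]1(O[Si](C)(C)C)C(C)(C)C[C@H](O[Si](C)(C)C)C[C@]1(C)O[Si](C)(C)C
F5 | step 24 | (2E,4E)-3-methyl-5-[(1R,2S,4S)-2,6,6-trimethyl-1,2,4-tris(trimethylsilyloxy)cyclohexyl]penta-2,4-dienal | O=C/C=C(C)/C=C/[C@@]1(O[Si](C)(C)C)C(C)(C)C[C@H](O[Si](C)(C)C)C[C@]1(C)O[Si](C)(C)C
F6 | step 24 | (2E,4E,6E,8E,10E,12E)-13-[(1R,4R)-4-hydroxy-2,6,6-trimethylcyclohex-2-en-1-yl]-2,7,11-trimethyltrideca-2,4,6,8,10,12-hexaen-1-ol | CC1=C[C@H](O)CC(C)(C)[C@H]1/C=C/C(C)=C/C=C/C(C)=C/C=C/C=C(C)/CO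
F7 | step 24 | [(2E,4E,6E,8E,10E,12E)-13-[(1R,4R)-4-hydroxy-2,6,6-trimethylcyclohex-2-en-1-yl]-2,7,11-trimethyltrideca-2,4,6,8,10,12-hexaen-1-yl]triphenylphosphonium bromide | CC1=C[C@H](O)CC(C)(C)[C@H]1/C=C/C(C)=C/C=C/C(C)=C/C=C/C=C(C)/C[P+](c2ccccc2)(c3ccccc3)c4ccccc4.[Br-]
F8 | step 24 | 5,6-dihydroxylutein 3,5,6-tris(trimethylsilyl) ether | CC1=C[C@H](O)CC(C)(C)[C@H]1/C=C/C(C)=C/C=C/C(C)=C/C=C/C=C(C)/C=C/C=C(C)/C=C/[C@@]2(O[Si](C)(C)C)C(C)(C)C[C@H](O[Si](C)(C)C)C[C@]2(C)O[Si](C)(C)C
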